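**Assumption:** the two naphthazarin tautomers (side chain on the quinone ring or on the dihydroxybenzene ring) interconvert rapidly and are one compound. The target is the (S)-ester, as the SMILES shows.

## Retrosynthetic overview

1. The naphthazarin core is disconnected by a [4+2] between a chiral 2-substituted p-benzoquinone and 2,5-bis(trimethylsiloxy)furan. Bridge hydrolysis and double enolization give the 5,8-dihydroxy ring at the correct oxidation level, so no phenol protecting groups are needed.
2. The quinone comes from oxidative dearomatization (CAN) of the corresponding 2,5-dimethoxyphenyl ester.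
3. The side chain: ester from the alcohol; prenyl terminus from an allyl group by cross-metathesis; the (S)-carbinol from Brown allylation of 2,5-dimethoxybenzaldehyde.
4. Ring order: the purchased benzene ring becomes the quinone ring; the dihydroxybenzene ring is built last, from succinic anhydride via the silyloxyfuran.

## Route

**Step 1**
Reactants: 1, 2,5-dimethoxybenzaldehyde; 2, allylmagnesium bromide
Product: 3, (S)-1-(2,5-dimethoxyphenyl)but-3-en-1-ol
Conditions: (−)-Ipc2BOMe [from (+)-α-pinene], 2, Et2O, 0 °C; then 1, −78 °C; NaOH, H2O2
Reagents that add atoms: allylmagnesium bromide, C=CC[Mg]Br (allyl group, delivered as B-allyldiisopinocampheylborane)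
Why: Brown asymmetric allylboration through a chair transition state; the (+)-α-pinene-derived reagent adds allyl to the Si face of aryl aldehydes, which gives the (S)-carbinol (the same sense as (S)-1-phenylbut-3-en-1-ol from benzaldehyde).

**Step 2**
Reactants: 3, (S)-1-(2,5-dimethoxyphenyl)but-3-en-1-ol; 4, 2-methyl-2-butene
Product: 5, (S)-1-(2,5-dimethoxyphenyl)-4-methylpent-3-en-1-ol
Conditions: Grubbs II (3 mol%), 2-methyl-2-butene/CH2Cl2 (1:1), 35 °C
Reagents that add atoms: 2-methyl-2-butene, CC=C(C)C (isopropylidene terminus)
Why: Olefin cross-metathesis of a terminal alkene with excess 2-methyl-2-butene reliably converts allyl into prenyl and gives the linear side chain that direct prenyl-metal addition would not; the stereocenter is untouched.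

**Step 3**
Reactants: 5, (S)-1-(2,5-dimethoxyphenyl)-4-methylpent-3-en-1-ol; 6, isovaleryl chloride (3-methylbutanoyl chloride)
Product: 7, (S)-1-(2,5-dimethoxyphenyl)-4-methylpent-3-en-1-yl 3-methylbutanoate
Conditions: 6, Et3N, DMAP (cat.), CH2Cl2, 0 °C to rt
Reagents that add atoms: isovaleryl chloride, CC(C)CC(=O)Cl
Why: DMAP-catalysed O-acylation of the secondary alcohol proceeds with retention, since the C–O bond is not broken; the ester also shields the benzylic position in the next step.

**Step 4**
Reactants: 7, (S)-1-(2,5-dimethoxyphenyl)-4-methylpent-3-en-1-yl 3-methylbutanoate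
Product: 8, (S)-1-(3,6-dioxocyclohexa-1,4-dien-1-yl)-4-methylpent-3-en-1-yl 3-methylbutanoate (the 2-substituted 1,4-benzoquinone)
Conditions: CAN (2.5 equiv), MeCN/H2O (2:1), 0 °C, 15 min
Reagents that add atoms: water, O (quinone oxygens; both methoxy groups leave as methanol)
Why: CAN oxidative demethylation (oxidative dearomatization) of a 1,4-dimethoxyarene to the p-quinone is fast at 0 °C and tolerates the trisubstituted alkene and the ester; the stereocenter is not involved.

**Step 5**
Reactants: 9, succinic anhydride; 10, chlorotrimethylsilane
Product: 11, 2,5-bis(trimethylsiloxy)furan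
Conditions: TMSCl (2.5 equiv), Et3N (2.5 equiv), ZnCl2 (cat.), MeCN, rt to 50 °C; filter, distil under reduced pressure
Reagents that add atoms: chlorotrimethylsilane, C[Si](C)(C)Cl
Why: Double soft enolization and O-silylation of the anhydride gives the aromatic bis(silyl enol ether), a known electron-rich furan diene.

**Step 6 (key step)**
Reactants: 8, the chiral benzoquinone; 11, 2,5-bis(trimethylsiloxy)furan
Product: 12, isovalerylalkannin, (S)-1-(5,8-dihydroxy-1,4-dioxo-1,4-dihydronaphthalen-2-yl)-4-methylpent-3-en-1-yl 3-methylbutanoate
Conditions: 11 (1.5 equiv), CH2Cl2, −20 °C to rt; then 1 M HCl/THF, rt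
Reagents that add atoms: 2,5-bis(trimethylsiloxy)furan, C[Si](C)(C)Oc1ccc(O[Si](C)(C)C)o1 (four carbons and two oxygens)
Why: Diels–Alder cycloaddition of the electron-rich silyloxyfuran (which loses its aromaticity) to the unsubstituted C5=C6 bond of the quinone; acid hydrolysis opens the bis-silyl ketal bridge to an ene-1,4-dione, and the resulting 4a,8a-dihydro-tetraone enolizes twice to the naphthazarin with no redox adjustment. The diene is symmetric and all new sp3 centres are erased on aromatization, so only the existing (S)-centre remains.

## Compound list

1 | 2,5-dimethoxybenzaldehyde | COc1ccc(OC)c(C=O)c1 | starting material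
2 | allylmagnesium bromide | C=CC[Mg]Br | starting material
3 | (S)-1-(2,5-dimethoxyphenyl)but-3-en-1-ol | C=CC[C@H](O)c1cc(OC)ccc1OC | intermediate
4 | 2-methyl-2-butene | CC=C(C)C | starting material
5 | (S)-1-(2,5-dimethoxyphenyl)-4-methylpent-3-en-1-ol | CC(C)=CC[C@H](O)c1cc(OC)ccc1OC | intermediate
6 | isovaleryl chloride | CC(C)CC(=O)Cl | starting material
7 | (S)-1-(2,5-dimethoxyphenyl)-4-methylpent-3-en-1-yl 3-methylbutanoate | CC(C)=CC[C@H](OC(=O)CC(C)C)c1cc(OC)ccc1OC | intermediate
8 | (S)-1-(3,6-dioxocyclohexa-1,4-dien-1-yl)-4-methylpent-3-en-1-yl 3-methylbutanoate | CC(C)=CC[C@H](OC(=O)CC(C)C)C1=CC(=O)C=CC1=O | intermediate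
9 | succinic anhydride | O=C1CCC(=O)O1 | starting material
10 | chlorotrimethylsilane | C[Si](C)(C)Cl | starting material
11 | 2,5-bis(trimethylsiloxy)furan | C[Si](C)(C)Oc1ccc(O[Si](C)(C)C)o1 | intermediate
12 | isovalerylalkannin | CC(C)=CC[C@H](OC(=O)CC(C)C)C1=CC(=O)c2c(O)ccc(O)c2C1=O | target

## Summary

Total steps: 6.
Longest linear sequence: 5 (steps 1, 2, 3, 4, 6); step 5 is a one-step convergent branch.

Steps most likely to fail:

1. **Step 6 (furan Diels–Alder and aromatization).** The silyloxyfuran may instead undergo Mukaiyama–Michael addition or electron transfer with the quinone, or add at the substituted double bond. Fallback: build the naphthalene first. Run steps 1–3 on 1,4,5,8-tetramethoxynaphthalene-2-carbaldehyde and unveil the naphthazarin by two-stage oxidative demethylation (CAN, then AgO/HNO3 followed by dithionite reduction of the diquinone).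
2. **Step 4 (CAN oxidation).** Biquinone dimers, benzylic ester loss or alkene oxidation could erode the yield. Fallback: change the protecting-group strategy. Start from 2,5-bis(TBS-oxy)benzaldehyde (from gentisaldehyde), so the quinone is released by fluoride desilylation and mild Ag2O or air oxidation of the free hydroquinone, with no oxidative demethylation.
3. **Step 1 (enantioselectivity with the ortho-methoxy aldehyde).** The ee may fall short of 95%, and the sense must be confirmed by Mosher ester or chiral HPLC. Fallback: make the ketone instead (2-lithio-1,4-dimethoxybenzene plus the Weinreb amide of 4-methylpent-3-enoic acid) and reduce it with (R)-Me-CBS/BH3, which should give (S)-5 directly and removes the metathesis step.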